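**Plan**
1. Retrosynthesis: the MOM ether and the C4 dithiane come off last. The O1–C8a aryl ether bond is cut first, which opens ring C to a C8a bromide and a C2 carbinol. The C3–C4 bond is cut next (dithiane anion plus epoxide), and the two prenyl groups are traced back through C-allyl groups to O-allyl ethers.
2. Forward: ring A is dressed on 2-bromo-4-hydroxybenzaldehyde (two allylation/Claisen cycles, dithiane, MOM, cross-metathesis to prenyl). The chain is joined by opening (R)-3,4-dimethoxystyrene oxide with the lithiated dithiane, ring C is closed by palladium-catalysed C(aryl)–O coupling, and the C4 ketone and 7-OH are then unmasked.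
3. Stereochemistry: C2 is the only stereocentre. It is set by CBS reduction of 2-bromo-1-(3,4-dimethoxyphenyl)ethanone, and no later step breaks a bond at it.
4. Enabling feature: O1 links the ring A carbon C8a to the stereocentre C2. The C2–O bond can therefore arrive as a secondary benzylic alcohol of fixed configuration, and only O1–C8a has to be made, at a carbon that can carry bromine.

Key step: step 10

Remark: atom labels (O1, C2, C3, C4, C4a, C5 to C8, C8a) are those of the chroman-4-one core, ring A being the benzo ring and ring C the oxygen heterocycle; the first Claisen rearrangement is assumed to favour the ortho carbon next to bromine, so the route is written for that isomer and the minor 5-allyl isomer is removed by chromatography after step 2.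

**Step 1**
Reactants: 1 2-bromo-4-hydroxybenzaldehyde; 2 allyl bromide
Product: 3 4-(allyloxy)-2-bromobenzaldehyde
Conditions: allyl bromide (1.2 equiv), K2CO3, DMF, rt
Reagents that add atoms: allyl bromide, C=CCBr
Why: Williamson etherification of a phenol made acidic by the para-formyl group, for which K2CO3 is sufficient and C-alkylation does not compete.

**Step 2**
Reactants: 3 4-(allyloxy)-2-bromobenzaldehyde
Product: 4 3-allyl-2-bromo-4-hydroxybenzaldehyde
Conditions: N,N-diethylaniline, 195 °C, Ar; chromatography
Reagents that add atoms: none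
Why: An aromatic Claisen rearrangement ([3,3]-sigmatropic shift, then tautomerisation) moves the allyl group to an ortho carbon, by preference to the one next to bromine as is usual for aryl allyl ethers with an electron-withdrawing meta substituent, and the minor 5-allyl isomer is separated at this stage.

**Step 3**
Reactants: 4 3-allyl-2-bromo-4-hydroxybenzaldehyde; 2 allyl bromide
Product: 5 3-allyl-4-(allyloxy)-2-bromobenzaldehyde
Conditions: allyl bromide (1.3 equiv), K2CO3, DMF, 40 °C
Reagents that add atoms: allyl bromide, C=CCBr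
Why: Williamson etherification of the phenoxide, the ortho-allyl group being too small to hinder O-alkylation.

**Step 4**
Reactants: 5 3-allyl-4-(allyloxy)-2-bromobenzaldehyde
Product: 6 3,5-diallyl-2-bromo-4-hydroxybenzaldehyde
Conditions: N,N-diethylaniline, 195 °C, Ar
Reagents that add atoms: none
Why: A second aromatic Claisen rearrangement can deliver the allyl group only to C5 of the benzaldehyde, the one free ortho position, because C3 already carries an allyl group and the para position carries the formyl group.

**Step 5**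
Reactants: 6 3,5-diallyl-2-bromo-4-hydroxybenzaldehyde; 7 propane-1,3-dithiol
Product: 8 2,6-diallyl-3-bromo-4-(1,3-dithian-2-yl)phenol
Conditions: propane-1,3-dithiol (1.1 equiv), BF3·OEt2 (20 mol%), CH2Cl2, 0 °C to rt
Reagents that add atoms: propane-1,3-dithiol, SCCCS
Why: Lewis-acid-catalysed dithioacetalisation of the aromatic aldehyde is placed here because terminal allyl groups and a free phenol tolerate BF3 with a thiol, whereas a MOM ether or prenyl groups would be at risk.

**Step 6**
Reactants: 8 2,6-diallyl-3-bromo-4-(1,3-dithian-2-yl)phenol; 9 chloromethyl methyl ether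
Product: 10 2-[3,5-diallyl-2-bromo-4-(methoxymethoxy)phenyl]-1,3-dithiane
Conditions: NaH, THF, 0 °C; MOMCl, 0 °C to rt
Reagents that add atoms: chloromethyl methyl ether, COCCl
Why: O-alkylation of the sodium phenoxide gives an acetal that withstands the amide base, the carbonate base and the alkylative dithiane hydrolysis that follow.

**Step 7**
Reactants: 10 2-[3,5-diallyl-2-bromo-4-(methoxymethoxy)phenyl]-1,3-dithiane; 11 2-methyl-2-butene
Product: 12 2-[2-bromo-4-(methoxymethoxy)-3,5-bis(3-methylbut-2-enyl)phenyl]-1,3-dithiane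
Conditions: second-generation Grubbs catalyst, (H2IMes)(PCy3)Cl2Ru=CHPh (5 mol%), 2-methyl-2-butene/CH2Cl2 1:1, 40 °C, sealed vessel
Reagents that add atoms: 2-methyl-2-butene, CC=C(C)C
Why: Olefin cross-metathesis with excess 2-methyl-2-butene exchanges each terminal CH2 for C(CH3)2 with loss of propene, a standard allyl-to-prenyl conversion with N-heterocyclic-carbene ruthenium catalysts, which generally tolerate aryl bromides and dithioacetals.

**Step 8**
Reactants: 13 2-bromo-1-(3,4-dimethoxyphenyl)ethanone
Product: 15 (2R)-2-(3,4-dimethoxyphenyl)oxirane, via (R)-bromohydrin 14 (not isolated)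
Conditions: (R)-2-methyl-CBS-oxazaborolidine [(R)-1-methyl-3,3-diphenyltetrahydro-1H,3H-pyrrolo[1,2-c][1,3,2]oxazaborole] (10 mol%), BH3·SMe2 (0.7 equiv), THF, 0 °C; MeOH; then 2 M NaOH (aq), rt
Reagents that add atoms: none
Why: In the Corey–Bakshi–Shibata reduction the (R)-oxazaborolidine binds the ketone with the aryl group as the large substituent and delivers hydride to the face that gives the (R)-bromohydrin, and the following intramolecular Williamson closure at the primary carbon leaves the new stereocentre untouched.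

**Step 9**
Reactants: 12 2-[2-bromo-4-(methoxymethoxy)-3,5-bis(3-methylbut-2-enyl)phenyl]-1,3-dithiane; 15 (2R)-2-(3,4-dimethoxyphenyl)oxirane
Product: 17 (1S)-2-{2-[2-bromo-4-(methoxymethoxy)-3,5-bis(3-methylbut-2-enyl)phenyl]-1,3-dithian-2-yl}-1-(3,4-dimethoxyphenyl)ethanol, via lithiated dithiane 16 (not isolated)
Conditions: LiN(iPr)2 (1.1 equiv), THF, −78 to −30 °C; 15 (1.3 equiv), DMPU, −30 to 0 °C; H2O
Reagents that add atoms: none
Why: In this Corey–Seebach umpolung the amide base removes the dithiane C2–H without halogen–lithium exchange at the aryl bromide, and the bulky carbanion opens the epoxide by SN2 attack at its unsubstituted carbon, so the benzylic C–O bond keeps its configuration (the descriptor changes from R to S only because the CIP ranking of the neighbours changes).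

**Step 10**
Reactants: 17 (1S)-2-{2-[2-bromo-4-(methoxymethoxy)-3,5-bis(3-methylbut-2-enyl)phenyl]-1,3-dithian-2-yl}-1-(3,4-dimethoxyphenyl)ethanol
Product: 18 (2S)-2-(3,4-dimethoxyphenyl)-7-(methoxymethoxy)-6,8-bis(3-methylbut-2-enyl)-2,3-dihydrospiro[chromene-4,2'-[1,3]dithiane]
Conditions: Pd(OAc)2 (5 mol%), 2-(di-tert-butylphosphino)-1,1'-binaphthyl (6 mol%), Cs2CO3 (1.5 equiv), toluene, 80 °C
Reagents that add atoms: none
Why: Zerovalent palladium, formed in situ from Pd(OAc)2 and the phosphine, inserts into the C8a–Br bond, the caesium alkoxide of the C2 carbinol replaces bromide on the metal, and C–O reductive elimination from the seven-membered aryl(alkoxo)palladium chelate releases the chroman. The closest known reaction type is the Buchwald–Hartwig-type intramolecular etherification of aryl bromides with secondary alcohols, which gives chromans without loss of carbinol configuration. The six-membered ring C closes by O1–C8a bond formation at the aryl carbon, helped by the quaternary dithiane carbon C4, which holds the arene and the carbinol side chain close together (Thorpe–Ingold effect). No stereocentre is created: the C2–O bond is never broken, so the configuration set in step 8 is carried over and the descriptor stays S. The selectivity needed is reductive elimination ahead of beta-hydride elimination of the benzylic alkoxide, which the bulky electron-rich di-tert-butyl biaryl phosphine secures, while the prenyl groups stay out of play because their trisubstituted alkenes insert slowly and carbopalladation from C8a would require a four-membered ring. C4 is kept as the dithiane because the free beta-hydroxy ketone would undergo retro-aldol cleavage or dehydration with Cs2CO3.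

**Step 11**
Reactants: 18 (2S)-2-(3,4-dimethoxyphenyl)-7-(methoxymethoxy)-6,8-bis(3-methylbut-2-enyl)-2,3-dihydrospiro[chromene-4,2'-[1,3]dithiane]
Product: 19 (2S)-2-(3,4-dimethoxyphenyl)-7-(methoxymethoxy)-6,8-bis(3-methylbut-2-enyl)chroman-4-one
Conditions: MeI (excess), CaCO3, MeCN/H2O 4:1, 45 °C
Reagents that add atoms: water, O
Why: S-Methylation turns the dithiane into a sulfonium leaving group and water then delivers the ketone (alkylative dithioacetal hydrolysis), a method that spares the trisubstituted alkenes and, buffered by CaCO3, neither cleaves the MOM ether nor opens the flavanone by retro-oxa-Michael reaction.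

**Step 12**
Reactants: 19 (2S)-2-(3,4-dimethoxyphenyl)-7-(methoxymethoxy)-6,8-bis(3-methylbut-2-enyl)chroman-4-one
Product: 20 (2S)-2-(3,4-dimethoxyphenyl)-7-hydroxy-6,8-bis(3-methylbut-2-enyl)chroman-4-one (IN0946)
Conditions: 3 M HCl (aq), MeOH, 40 °C
Reagents that add atoms: none
Why: Acid-catalysed cleavage of the MOM acetal in methanol is standard for prenylated flavanones, and is kept dilute and only warm so that neither addition of the phenol to a prenyl group nor epimerisation at C2 should intervene.

**Compound list**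
1 | 2-bromo-4-hydroxybenzaldehyde | O=Cc1ccc(O)cc1Br | starting material
2 | allyl bromide | C=CCBr | starting material
3 | 4-(allyloxy)-2-bromobenzaldehyde | O=Cc1ccc(OCC=C)cc1Br | intermediate
4 | 3-allyl-2-bromo-4-hydroxybenzaldehyde | O=Cc1ccc(O)c(CC=C)c1Br | intermediate
5 | 3-allyl-4-(allyloxy)-2-bromobenzaldehyde | O=Cc1ccc(OCC=C)c(CC=C)c1Br | intermediate
6 | 3,5-diallyl-2-bromo-4-hydroxybenzaldehyde | O=Cc1cc(CC=C)c(O)c(CC=C)c1Br | intermediate
7 | propane-1,3-dithiol | SCCCS | starting material
8 | 2,6-diallyl-3-bromo-4-(1,3-dithian-2-yl)phenol | C=CCc1cc(C2SCCCS2)c(Br)c(CC=C)c1O | intermediate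
9 | chloromethyl methyl ether | COCCl | starting material
10 | 2-[3,5-diallyl-2-bromo-4-(methoxymethoxy)phenyl]-1,3-dithiane | C=CCc1cc(C2SCCCS2)c(Br)c(CC=C)c1OCOC | intermediate
11 | 2-methyl-2-butene | CC=C(C)C | starting material
12 | 2-[2-bromo-4-(methoxymethoxy)-3,5-bis(3-methylbut-2-enyl)phenyl]-1,3-dithiane | COCOc1c(CC=C(C)C)cc(C2SCCCS2)c(Br)c1CC=C(C)C | intermediate
13 | 2-bromo-1-(3,4-dimethoxyphenyl)ethanone | COc1ccc(C(=O)CBr)cc1OC | starting material
14 | (1R)-2-bromo-1-(3,4-dimethoxyphenyl)ethanol | COc1ccc([C@@H](O)CBr)cc1OC | intermediate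
15 | (2R)-2-(3,4-dimethoxyphenyl)oxirane | COc1ccc([C@@H]2CO2)cc1OC | intermediate
16 | {2-[2-bromo-4-(methoxymethoxy)-3,5-bis(3-methylbut-2-enyl)phenyl]-1,3-dithian-2-yl}lithium | [Li]C1(SCCCS1)c1cc(CC=C(C)C)c(OCOC)c(CC=C(C)C)c1Br | intermediate
17 | (1S)-2-{2-[2-bromo-4-(methoxymethoxy)-3,5-bis(3-methylbut-2-enyl)phenyl]-1,3-dithian-2-yl}-1-(3,4-dimethoxyphenyl)ethanol | COc1ccc([C@@H](O)CC2(SCCCS2)c2cc(CC=C(C)C)c(OCOC)c(CC=C(C)C)c2Br)cc1OC | intermediate
18 | (2S)-2-(3,4-dimethoxyphenyl)-7-(methoxymethoxy)-6,8-bis(3-methylbut-2-enyl)-2,3-dihydrospiro[chromene-4,2'-[1,3]dithiane] | COc1ccc([C@@H]2CC3(SCCCS3)c3cc(CC=C(C)C)c(OCOC)c(CC=C(C)C)c3O2)cc1OC | intermediate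
19 | (2S)-2-(3,4-dimethoxyphenyl)-7-(methoxymethoxy)-6,8-bis(3-methylbut-2-enyl)chroman-4-one | COc1ccc([C@@H]2CC(=O)c3cc(CC=C(C)C)c(OCOC)c(CC=C(C)C)c3O2)cc1OC | intermediate
20 | (2S)-2-(3,4-dimethoxyphenyl)-7-hydroxy-6,8-bis(3-methylbut-2-enyl)chroman-4-one | COc1ccc([C@@H]2CC(=O)c3cc(CC=C(C)C)c(O)c(CC=C(C)C)c3O2)cc1OC | target

**Step count**
Total: 12 steps. Longest linear sequence: 11 steps (steps 1 to 7 and 9 to 12); the epoxide branch is step 8.

**Steps most likely to fail**

Step 10. A dithiane sulfur sits one atom from the metalated carbon and may bind the arylpalladium intermediate so that alkoxide exchange stalls, or beta-hydride elimination of the benzylic alkoxide may outrun C–O reductive elimination at the doubly ortho-substituted bromide. The fallback removes sulfur before ring closure and changes the metal. It sets out from 17. Alkylative hydrolysis (MeI, CaCO3, aqueous MeCN) should give (3S)-1-[2-bromo-4-(methoxymethoxy)-3,5-bis(3-methylbut-2-enyl)phenyl]-3-(3,4-dimethoxyphenyl)-3-hydroxypropan-1-one F1. Narasaka–Prasad reduction (Et2BOMe, NaBH4, THF/MeOH, −78 °C) should then give the syn diol (1R,3S)-1-[2-bromo-4-(methoxymethoxy)-3,5-bis(3-methylbut-2-enyl)phenyl]-3-(3,4-dimethoxyphenyl)propane-1,3-diol F2. Copper-catalysed Ullmann-type etherification (CuI, 3,4,7,8-tetramethyl-1,10-phenanthroline, Cs2CO3, toluene, 110 °C) should close ring C through the C2 hydroxyl only, since the C4 hydroxyl could reach C8a only through a four-membered ring; this gives (2S,4R)-2-(3,4-dimethoxyphenyl)-7-(methoxymethoxy)-6,8-bis(3-methylbut-2-enyl)chroman-4-ol F3. Dess–Martin oxidation (NaHCO3, CH2Cl2) of the benzylic alcohol returns to the route at 19.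

Step 9. Deprotonation of the hindered, ortho-brominated aryl dithiane may be incomplete, and the carbanion may react slowly or attack the benzylic carbon of the electron-rich epoxide. The fallback builds the C3–C4 bond without a carbanion at C4 and sets C2 by ketone reduction. It sets out from 6. MOM protection (NaH, MOMCl 9) gives 3,5-diallyl-2-bromo-4-(methoxymethoxy)benzaldehyde F4, and cross-metathesis with 11 (second-generation Grubbs catalyst) gives 2-bromo-4-(methoxymethoxy)-3,5-bis(3-methylbut-2-enyl)benzaldehyde F5. Ohira–Bestmann homologation (dimethyl (1-diazo-2-oxopropyl)phosphonate, K2CO3, MeOH) gives 2-bromo-1-ethynyl-4-(methoxymethoxy)-3,5-bis(3-methylbut-2-enyl)benzene F6. The lithium acetylide (LiN(SiMe3)2, THF, −78 °C) is acylated with N,3,4-trimethoxy-N-methylbenzamide to give 3-[2-bromo-4-(methoxymethoxy)-3,5-bis(3-methylbut-2-enyl)phenyl]-1-(3,4-dimethoxyphenyl)prop-2-yn-1-one F7. Double conjugate addition of 7 (NaOMe, MeOH/CH2Cl2, −10 °C) places both sulfur atoms on the carbon that bears ring A and gives 2-{2-[2-bromo-4-(methoxymethoxy)-3,5-bis(3-methylbut-2-enyl)phenyl]-1,3-dithian-2-yl}-1-(3,4-dimethoxyphenyl)ethanone F8. CBS reduction with the (R)-oxazaborolidine and BH3·SMe2 returns to the route at 17.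

Step 7. Sulfur coordination may slow the ruthenium carbene so that exchange of both allyl groups stalls, or the allyl double bonds may migrate into conjugation before they are exchanged. The fallback carries out the metathesis before any sulfur is present. It sets out from 6. Cross-metathesis of the free phenol aldehyde with 11 (second-generation Grubbs catalyst, CH2Cl2, 40 °C) gives 2-bromo-4-hydroxy-3,5-bis(3-methylbut-2-enyl)benzaldehyde F9. Dithioacetalisation with 7 and BF3·OEt2 at −30 °C, cold enough that addition of the phenol or the thiol to the prenyl groups should stay slow, gives 3-bromo-4-(1,3-dithian-2-yl)-2,6-bis(3-methylbut-2-enyl)phenol F10. MOM protection (NaH, MOMCl 9) returns to the route at 12.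

**Further compounds**
F1 | step 10 | (3S)-1-[2-bromo-4-(methoxymethoxy)-3,5-bis(3-methylbut-2-enyl)phenyl]-3-(3,4-dimethoxyphenyl)-3-hydroxypropan-1-one | COc1ccc([C@@H](O)CC(=O)c2cc(CC=C(C)C)c(OCOC)c(CC=C(C)C)c2Br)cc1OC
F2 | step 10 | (1R,3S)-1-[2-bromo-4-(methoxymethoxy)-3,5-bis(3-methylbut-2-enyl)phenyl]-3-(3,4-dimethoxyphenyl)propane-1,3-diol | COc1ccc([C@@H](O)C[C@@H](O)c2cc(CC=C(C)C)c(OCOC)c(CC=C(C)C)c2Br)cc1OC
F3 | step 10 | (2S,4R)-2-(3,4-dimethoxyphenyl)-7-(methoxymethoxy)-6,8-bis(3-methylbut-2-enyl)chroman-4-ol | COc1ccc([C@@H]2C[C@@H](O)c3cc(CC=C(C)C)c(OCOC)c(CC=C(C)C)c3O2)cc1OC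
F4 | step 9 | 3,5-diallyl-2-bromo-4-(methoxymethoxy)benzaldehyde | O=Cc1cc(CC=C)c(OCOC)c(CC=C)c1Br
F5 | step 9 | 2-bromo-4-(methoxymethoxy)-3,5-bis(3-methylbut-2-enyl)benzaldehyde | O=Cc1cc(CC=C(C)C)c(OCOC)c(CC=C(C)C)c1Br
F6 | step 9 | 2-bromo-1-ethynyl-4-(methoxymethoxy)-3,5-bis(3-methylbut-2-enyl)benzene | C#Cc1cc(CC=C(C)C)c(OCOC)c(CC=C(C)C)c1Br
F7 | step 9 | 3-[2-bromo-4-(methoxymethoxy)-3,5-bis(3-methylbut-2-enyl)phenyl]-1-(3,4-dimethoxyphenyl)prop-2-yn-1-one | COc1ccc(C(=O)C#Cc2cc(CC=C(C)C)c(OCOC)c(CC=C(C)C)c2Br)cc1OC
F8 | step 9 | 2-{2-[2-bromo-4-(methoxymethoxy)-3,5-bis(3-methylbut-2-enyl)phenyl]-1,3-dithian-2-yl}-1-(3,4-dimethoxyphenyl)ethanone | COc1ccc(C(=O)CC2(SCCCS2)c2cc(CC=C(C)C)c(OCOC)c(CC=C(C)C)c2Br)cc1OC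
F9 | step 7 | 2-bromo-4-hydroxy-3,5-bis(3-methylbut-2-enyl)benzaldehyde | O=Cc1cc(CC=C(C)C)c(O)c(CC=C(C)C)c1Br
F10 | step 7 | 3-bromo-4-(1,3-dithian-2-yl)-2,6-bis(3-methylbut-2-enyl)phenol | CC(C)=CCc1cc(C2SCCCS2)c(Br)c(CC=C(C)C)c1O
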